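**Plan**

1. Numbering: ten-membered carbocycle C1–C10 (ether O between C2 and C9, =CH2 on C7), cyclohexane C1/C10–C14, lactone C14–C15(Me)–C16(=O)–O–C3. Cuts, in retrosynthetic order: ester C–O at C6 and C4; C6–C7 (ten-membered ring); lactone O–C3 together with C4–O (one epoxide); C8–C9; C10–C11 together with C1–H; C9=C10 of a butenolide; C2–C3.
2. Enabling feature: in the cyclohexane the tertiary carbinol C11 lies β to the ring-ether carbon C9 through C10, and C1 bears only H besides carbon. With C9 raised to the lactone level, C9(=O)–C10–C11(OH)Me is an aldol retron and C1 a hydride entry point, so a C1=C10 butenolide with a 3-oxobutyl arm on C14 folds into the cis-fused cyclohexane/γ-lactone in one reductive event.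
3. Forward: (R)-limonene oxide gives C1, C2 and C11–C17 as an open-chain keto-enal and a Z-iodoalkene gives C3–C6. Then butenolide (future tetrahydrofuran) → cyclohexane (key step) → tetrahydrofuran with C8/C7 on C9 → seven-membered lactone → ten-membered ring → C6 ester.
4. Stereochemistry: C14 from limonene; C2 by ligand control in the fragment coupling; C1, C10, C11 relayed from C2 in the key step; C15 by hydroboration anti to C1; C9 by exo attack on the bicyclic oxocarbenium ion; C3/C4 by face-selective epoxidation and invertive lactonization; C6 in the ring-closing addition.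

Key step: step 7

Remark: read literally, the SMILES places C3 and C8 on opposite faces of the tetrahydrofuran (2R,9S, a 2,5-trans ring spanned by the ten-membered carbocycle) and C3 cis to C14; the route is built for exactly this configuration, which makes the final carbocycle strained.

**Step 1**
Reactants: 1 3-[(tert-butyldimethylsilyl)oxy]propanal
Product: 2 tert-butyl{[(3Z)-4-iodopent-3-en-1-yl]oxy}dimethylsilane
Conditions: EtPPh3I, n-BuLi, THF, rt; I2, −78 °C; NaHMDS, −20 °C; then 1, −78 → −20 °C
Reagents that add atoms: ethyltriphenylphosphonium iodide (CC[P+](c1ccccc1)(c1ccccc1)c1ccccc1.[I-]); iodine (II)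
Why: Stork–Zhao olefination with the α-iodoethylidene ylide should give the trisubstituted iodoalkene with iodine cis to the chain (Z), the geometry that becomes the Z C3=C4 olefin needed for the later anti-dioxygenation.

**Step 2**
Reactants: 3 (4R)-limonene 1,2-oxide (cis/trans mixture)
Product: 5 (3R)-6-oxo-3-(prop-1-en-2-yl)heptanal, via menthenediol 4 (not isolated)
Conditions: H5IO6, THF–H2O, 0 °C → rt
Reagents that add atoms: water (O)
Why: epoxide hydrolysis and periodate glycol cleavage in one pot open the ring between the future C11 and C2 and leave the isopropenyl group and the limonene stereocentre (C14) untouched.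

**Step 3**
Reactants: 5 (3R)-6-oxo-3-(prop-1-en-2-yl)heptanal
Product: 7 (3S)-2-methylidene-6-oxo-3-(prop-1-en-2-yl)heptanal, via Mannich base 6 (not isolated)
Conditions: CH2=NMe2+ I− (Eschenmoser's salt), Et3N, CH2Cl2, rt
Reagents that add atoms: N,N-dimethylmethyleneiminium iodide (C=[N+](C)C.[I-])
Why: Mannich α-methylenation, in which the aldehyde enol adds to the iminium salt much faster than the ketone and the β-amino aldehyde loses dimethylamine, should give the 2-substituted acrolein without touching C14.

**Step 4**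
Reactants: 7 (3S)-2-methylidene-6-oxo-3-(prop-1-en-2-yl)heptanal; 2 tert-butyl{[(3Z)-4-iodopent-3-en-1-yl]oxy}dimethylsilane
Product: 9 (5S,7S,8Z)-11-[(tert-butyldimethylsilyl)oxy]-7-hydroxy-8-methyl-6-methylidene-5-(prop-1-en-2-yl)undec-8-en-2-one, via alkenylchromium dichloride 8 (not isolated)
Conditions: CrCl2, NiCl2 (cat.), chiral N-mesyl-2-(4-isopropyl-4,5-dihydrooxazol-2-yl)-6-methylanilide ligand (enantiomer for Si-face addition), Et3N, THF, rt
Reagents that add atoms: none
Why: asymmetric Nozaki–Hiyama–Kishi reaction, in which the alkenylchromium species adds 1,2 to the aldehyde only (the ketone is inert), keeps the Z geometry and is steered by the chiral chromium ligand to the Si face, should set C2 (7S in 9).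

**Step 5**
Reactants: 9 divinyl carbinol
Product: 10 (5S,7S,8Z)-11-[(tert-butyldimethylsilyl)oxy]-8-methyl-6-methylidene-2-oxo-5-(prop-1-en-2-yl)undec-8-en-7-yl prop-2-enoate
Conditions: acryloyl chloride, iPr2NEt, DMAP (cat.), CH2Cl2, −78 → 0 °C
Reagents that add atoms: acryloyl chloride (C=CC(=O)Cl)
Why: O-acylation of the secondary alcohol under basic conditions, which avoid ionization of the bis-allylic carbinol, brings in the carbons that become C9 and C10.

**Step 6**
Reactants: 10 acrylate
Product: 11 (5S)-5-[(2Z)-5-(tert-butyldimethylsilyloxy)pent-2-en-2-yl]-4-[(3S)-2-methyl-6-oxohept-1-en-3-yl]furan-2(5H)-one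
Conditions: RuCl2(=CHPh)(H2IMes)(PCy3) (second-generation Grubbs catalyst, 5 mol%), toluene, 80 °C
Reagents that add atoms: none
Why: ring-closing metathesis between the acrylate and the adjacent 1,1-disubstituted olefin should form the five-membered butenolide (C9=O, C10=C1) with loss of ethylene, the trisubstituted C3=C4 and the remote isopropenyl olefins being much slower partners.

**Step 7**
Reactants: 11 keto-butenolide
Product: 13 (3R,3aS,4R,7R,7aS)-3-[(2Z)-5-(tert-butyldimethylsilyloxy)pent-2-en-2-yl]-7-hydroxy-7-methyl-4-(prop-1-en-2-yl)hexahydro-2-benzofuran-1(3H)-one, via copper enolate 12 (not isolated)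
Conditions: [(Ph3P)CuH]6 (Stryker's reagent, 0.5 equiv), degassed toluene, −40 → 0 °C; aq NH4Cl
Reagents that add atoms: none
Why: Monovalent copper hydride adds in conjugate fashion to C1 of the butenolide, and the copper enolate so formed (C9–O–Cu, nucleophilic at C10) is trapped at once by the tethered C11 methyl ketone, so the C10–C11 bond closes the cyclohexane before any protonation; the closest known reaction type is the copper-hydride reductive aldol cyclization of keto-enoates. The ring closes in the 6-(enolexo)-exo-trig mode. C1 is set because hydride enters anti to the alkenyl group on C2, which places C14 cis to C3; C10 is set because the ketone is tethered through C14 on that same face, so only the cis ring fusion can form. C11 is set by a chair Zimmerman–Traxler array in which copper bridges the lactone and ketone oxygens with the C14 isopropenyl group equatorial, which puts the new hydroxyl cis to C9 and the methyl axial. The step needs 1,4- over 1,2-reduction and no reduction of the isolated ketone or the two unactivated olefins, which the soft phosphine-ligated hydride secures; it also needs aldolization to outrun protonation, which the aprotic medium and the six-membered transition state secure.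

**Step 8**
Reactants: 13 hydroxy lactone
Product: 14 C11 triethylsilyl ether of 13
Conditions: Et3SiOTf, 2,6-lutidine, CH2Cl2, −78 → 0 °C
Reagents that add atoms: triethylsilyl trifluoromethanesulfonate (CC[Si](CC)(CC)OS(=O)(=O)C(F)(F)F)
Why: silylation of the hindered tertiary alcohol with the silyl triflate masks it so that it cannot compete as a nucleophile in the later epoxide opening or eliminate in the Lewis-acid step.

**Step 9**
Reactants: 14 silyl ether
Product: 16 lactone 14 with (2R)-1-hydroxypropan-2-yl in place of isopropenyl (C16–OH), via B-alkyl-9-BBN 15 (not isolated)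
Conditions: 9-BBN, THF, 0 °C → rt; then H2O2, aq NaOAc, 0 °C
Reagents that add atoms: 9-borabicyclo[3.3.1]nonane ([BH]1C2CCCC1CCC2); hydrogen peroxide (OO)
Why: hydroboration–oxidation in which 9-BBN selects the 1,1-disubstituted olefin over the trisubstituted one and adds, in the conformer with C14–H eclipsing the olefin, from the face opposite C1 (which carries the lactone ring) should set C15 by acyclic 1,2-induction; the boron stays only in 15 and is exchanged for the oxygen of hydrogen peroxide with retention.

**Step 10**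
Reactants: 16 hydroxy lactone
Product: 17 lactol of 16 (C9 hemiacetal, both anomers)
Conditions: DIBAL-H, CH2Cl2, −78 °C; aq KNaC4H4O6
Reagents that add atoms: none
Why: DIBAL-H reduction at −78 °C stops at the aluminium hemiacetal of the γ-lactone, the only carbonyl group present, and gives the lactol.

**Step 11**
Reactants: 17 lactol
Product: 18 C9,C16-di-O-acetate of 17
Conditions: Ac2O, pyridine, DMAP (cat.), CH2Cl2, 0 °C → rt
Reagents that add atoms: acetic anhydride (CC(=O)OC(C)=O)
Why: acetylation turns the lactol into an ionizable anomeric acetate and at the same time masks the primary C16 alcohol.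

**Step 12**
Reactants: 18 diacetate
Product: 19 (9S)-C9-(prop-2-yn-1-yl) tetrahydrofuran with the C16 acetate kept
Conditions: allenyltributylstannane, BF3·OEt2, CH2Cl2, −78 → −40 °C
Reagents that add atoms: allenyltributylstannane (C=C=C[Sn](CCCC)(CCCC)CCCC)
Why: Lewis-acid ionization gives the bicyclic oxocarbenium ion, which the allenylstannane should attack in SE2' fashion (C-glycosylation-type substitution) on the exo face, anti to the substituents on C2, C1 and C10 that all lie on the other face, so that C8 ends trans to them.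

**Step 13**
Reactants: 19 propargyl tetrahydrofuran acetate
Product: 20 C16 alcohol
Conditions: K2CO3, MeOH, 0 °C → rt
Reagents that add atoms: none
Why: mild transesterification removes the primary acetate without touching the silyl ethers or the alkyne.

**Step 14**
Reactants: 20 C16 alcohol
Product: 22 C16 carboxylic acid (15R), via aldehyde 21 (not isolated)
Conditions: TEMPO (cat.), PhI(OAc)2, MeCN–H2O (pH 7), rt
Reagents that add atoms: water (O)
Why: nitroxyl-catalysed oxidation with the trivalent iodine co-oxidant takes the primary alcohol through the aldehyde hydrate to the acid under near-neutral conditions that should not epimerize C15 or touch the olefin and alkyne.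

**Step 15**
Reactants: 22 alkenoic acid
Product: 24 seven-membered lactone C16(=O)–O–C3 with free 4-OH (3S,4R), via epoxy acid 23 (not isolated)
Conditions: mCPBA, CH2Cl2, 0 °C; then CSA (cat.), rt
Reagents that add atoms: 3-chloroperoxybenzoic acid (OOC(=O)c1cccc(Cl)c1)
Why: Prilezhaev epoxidation of the only olefin should occur, in the conformer with C2–H eclipsing C4–C5 (allylic 1,3-strain), on the face syn to the ring oxygen and anti to C1, and the C16 acid then opens the epoxide at tertiary C3 from the C1 side with inversion (acid-catalysed 7-exo-tet), giving the lactone oxygen on C3 and the hydroxyl on C4.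

**Step 16**
Reactants: 24 hydroxy lactone
Product: 25 4-O-octanoyl derivative of 24
Conditions: octanoyl chloride, pyridine, DMAP (cat.), CH2Cl2, 0 °C → rt
Reagents that add atoms: octanoyl chloride (CCCCCCCC(=O)Cl)
Why: acylation of the secondary C4 alcohol with the acid chloride under nucleophilic catalysis installs the octanoate.

**Step 17**
Reactants: 25 alkynyl octanoate
Product: 27 C7 iodoalkene (2-iodoallyl group on C9), via iodoalkenylborane 26 (not isolated)
Conditions: B-iodo-9-BBN, pentane–CH2Cl2, −20 °C; then AcOH, 0 °C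
Reagents that add atoms: B-iodo-9-borabicyclo[3.3.1]nonane (IB1C2CCCC1CCC2)
Why: haloboration adds B–I cis and Markovnikov across the terminal alkyne (iodine to the internal carbon C7) and protonolysis of the alkenylborane with acetic acid leaves the 2-iodoalkene.

**Step 18**
Reactants: 27 iodoalkene
Product: 28 6,11-diol
Conditions: HF·pyridine, pyridine, THF, 0 °C → rt
Reagents that add atoms: none
Why: fluoride-mediated desilylation removes the primary silyl ether and, more slowly, the tertiary triethylsilyl ether without affecting the esters, the lactone or the vinyl iodide.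

**Step 19**
Reactants: 28 diol
Product: 29 C6 aldehyde
Conditions: Dess–Martin periodinane, NaHCO3, CH2Cl2, 0 °C → rt
Reagents that add atoms: none
Why: Dess–Martin oxidation converts the primary alcohol to the aldehyde under buffered conditions and cannot oxidize the tertiary C11 alcohol.

**Step 20**
Reactants: 29 iodo aldehyde
Product: 31 6-O-debutyryl target (6R alcohol), via alkenylchromium dichloride 30 (not isolated)
Conditions: CrCl2 (10 equiv), NiCl2 (cat.), DMSO–THF, rt, 2 mM, slow addition
Reagents that add atoms: none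
Why: intramolecular Nozaki–Hiyama–Kishi reaction, in which the alkenylchromium species adds to the C6 aldehyde, should close the ten-membered carbocycle and create the exocyclic methylene and the C6 carbinol, the 6R configuration being expected from addition to the aldehyde face turned away from the C4 octanoate in the ring-forming conformer.

**Step 21**
Reactants: 31 macrocyclic alcohol
Product: 32 CNP0350718.2
Conditions: (n-PrCO)2O, Et3N, DMAP (cat.), CH2Cl2, 0 °C
Reagents that add atoms: butyric anhydride (CCCC(=O)OC(=O)CCC)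
Why: DMAP-catalysed acylation esterifies the secondary allylic C6 alcohol selectively over the hindered tertiary C11 alcohol and completes the target.

**Compound list**

1 | 3-[(tert-butyldimethylsilyl)oxy]propanal | O=CCCO[Si](C)(C)C(C)(C)C | starting material
2 | tert-butyl{[(3Z)-4-iodopent-3-en-1-yl]oxy}dimethylsilane (C3–C6 unit, I cis to C5) | I/C(C)=C\CCO[Si](C)(C)C(C)(C)C | intermediate
3 | (4R)-limonene 1,2-oxide (cis/trans mixture at the epoxide) | C12C[C@@H](CCC1(C)O2)C(C)=C | starting material
4 | (4R)-p-menth-8-ene-1,2-diol (not isolated) | OC1C[C@@H](CCC1(C)O)C(C)=C | intermediate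
5 | (3R)-6-oxo-3-(prop-1-en-2-yl)heptanal | O=CC[C@@H](CCC(C)=O)C(C)=C | intermediate
6 | 2-[(dimethylamino)methyl]-6-oxo-3-(prop-1-en-2-yl)heptanal, Mannich base (not isolated) | O=CC(CN(C)C)[C@@H](CCC(C)=O)C(C)=C | intermediate
7 | (3S)-2-methylidene-6-oxo-3-(prop-1-en-2-yl)heptanal | O=CC(=C)[C@@H](CCC(C)=O)C(C)=C | intermediate
8 | [(2Z)-5-(tert-butyldimethylsilyloxy)pent-2-en-2-yl]chromium dichloride (not isolated) | Cl[Cr](Cl)/C(C)=C\CCO[Si](C)(C)C(C)(C)C | intermediate
9 | (5S,7S,8Z)-11-[(tert-butyldimethylsilyl)oxy]-7-hydroxy-8-methyl-6-methylidene-5-(prop-1-en-2-yl)undec-8-en-2-one | O[C@@H](/C(C)=C\CCO[Si](C)(C)C(C)(C)C)C(=C)[C@@H](CCC(C)=O)C(C)=C | intermediate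
10 | (5S,7S,8Z)-11-[(tert-butyldimethylsilyl)oxy]-8-methyl-6-methylidene-2-oxo-5-(prop-1-en-2-yl)undec-8-en-7-yl prop-2-enoate | C=CC(=O)O[C@@H](/C(C)=C\CCO[Si](C)(C)C(C)(C)C)C(=C)[C@@H](CCC(C)=O)C(C)=C | intermediate
11 | (5S)-5-[(2Z)-5-(tert-butyldimethylsilyloxy)pent-2-en-2-yl]-4-[(3S)-2-methyl-6-oxohept-1-en-3-yl]furan-2(5H)-one | O=C1O[C@@H](/C(C)=C\CCO[Si](C)(C)C(C)(C)C)C(=C1)[C@@H](CCC(C)=O)C(C)=C | intermediate
12 | monovalent copper enolate of the 3,4-dihydro lactone, H added at C1 (phosphine ligands omitted; not isolated) | [Cu]OC=2O[C@@H](/C(C)=C\CCO[Si](C)(C)C(C)(C)C)[C@H](C=2)[C@@H](CCC(C)=O)C(C)=C | intermediate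
13 | (3R,3aS,4R,7R,7aS)-3-[(2Z)-5-(tert-butyldimethylsilyloxy)pent-2-en-2-yl]-7-hydroxy-7-methyl-4-(prop-1-en-2-yl)hexahydro-2-benzofuran-1(3H)-one | O=C1O[C@@H](/C(C)=C\CCO[Si](C)(C)C(C)(C)C)[C@H]2[C@@H](CC[C@@](C)(O)[C@H]21)C(C)=C | intermediate
14 | C11 triethylsilyl ether of 13 | O=C1O[C@@H](/C(C)=C\CCO[Si](C)(C)C(C)(C)C)[C@H]2[C@@H](CC[C@@](C)(O[Si](CC)(CC)CC)[C@H]21)C(C)=C | intermediate
15 | B-alkyl-9-BBN from 14, boron on C16 (not isolated) | O=C1O[C@@H](/C(C)=C\CCO[Si](C)(C)C(C)(C)C)[C@H]2[C@@H](CC[C@@](C)(O[Si](CC)(CC)CC)[C@H]21)[C@@H](C)CB3C4CCCC3CCC4 | intermediate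
16 | 14 with (2R)-1-hydroxypropan-2-yl in place of isopropenyl (C15 set, C16–OH) | O=C1O[C@@H](/C(C)=C\CCO[Si](C)(C)C(C)(C)C)[C@H]2[C@@H](CC[C@@](C)(O[Si](CC)(CC)CC)[C@H]21)[C@@H](C)CO | intermediate
17 | lactol of 16 (C9 hemiacetal, both anomers) | OC1O[C@@H](/C(C)=C\CCO[Si](C)(C)C(C)(C)C)[C@H]2[C@@H](CC[C@@](C)(O[Si](CC)(CC)CC)[C@H]21)[C@@H](C)CO | intermediate
18 | C9,C16-di-O-acetate of 17 (both anomers) | CC(=O)OC1O[C@@H](/C(C)=C\CCO[Si](C)(C)C(C)(C)C)[C@H]2[C@@H](CC[C@@](C)(O[Si](CC)(CC)CC)[C@H]21)[C@@H](C)COC(C)=O | intermediate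
19 | (9S)-C9-(prop-2-yn-1-yl) tetrahydrofuran, C8 trans to the C1, C2 and C10 substituents; C16 acetate | C#CC[C@@H]1O[C@@H](/C(C)=C\CCO[Si](C)(C)C(C)(C)C)[C@H]2[C@@H](CC[C@@](C)(O[Si](CC)(CC)CC)[C@H]21)[C@@H](C)COC(C)=O | intermediate
20 | C16 alcohol from 19 | C#CC[C@@H]1O[C@@H](/C(C)=C\CCO[Si](C)(C)C(C)(C)C)[C@H]2[C@@H](CC[C@@](C)(O[Si](CC)(CC)CC)[C@H]21)[C@@H](C)CO | intermediate
21 | C16 aldehyde (not isolated) | C#CC[C@@H]1O[C@@H](/C(C)=C\CCO[Si](C)(C)C(C)(C)C)[C@H]2[C@@H](CC[C@@](C)(O[Si](CC)(CC)CC)[C@H]21)[C@@H](C)C=O | intermediate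
22 | C16 carboxylic acid (15R) with Z C3=C4 olefin | C#CC[C@@H]1O[C@@H](/C(C)=C\CCO[Si](C)(C)C(C)(C)C)[C@H]2[C@@H](CC[C@@](C)(O[Si](CC)(CC)CC)[C@H]21)[C@@H](C)C(=O)O | intermediate
23 | 3,4-epoxide of 22, epoxide oxygen syn to the ring oxygen (not isolated) | C#CC[C@@H]1O[C@@H]([C@]3(C)O[C@@H]3CCO[Si](C)(C)C(C)(C)C)[C@H]2[C@@H](CC[C@@](C)(O[Si](CC)(CC)CC)[C@H]21)[C@@H](C)C(=O)O | intermediate
24 | seven-membered lactone C16(=O)–O–C3 with free 4-OH (3S,4R) | C#CC[C@@H]1O[C@@H]3[C@H]2[C@@H](CC[C@@](C)(O[Si](CC)(CC)CC)[C@H]21)[C@@H](C)C(=O)O[C@@]3(C)[C@H](O)CCO[Si](C)(C)C(C)(C)C | intermediate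
25 | 4-O-octanoyl derivative of 24 | C#CC[C@@H]1O[C@@H]3[C@H]2[C@@H](CC[C@@](C)(O[Si](CC)(CC)CC)[C@H]21)[C@@H](C)C(=O)O[C@@]3(C)[C@H](OC(=O)CCCCCCC)CCO[Si](C)(C)C(C)(C)C | intermediate
26 | (Z)-2-iodoalkenyl-9-BBN from 25 (not isolated) | I/C(=C\B4C5CCCC4CCC5)C[C@@H]1O[C@@H]3[C@H]2[C@@H](CC[C@@](C)(O[Si](CC)(CC)CC)[C@H]21)[C@@H](C)C(=O)O[C@@]3(C)[C@H](OC(=O)CCCCCCC)CCO[Si](C)(C)C(C)(C)C | intermediate
27 | C7 iodoalkene (C9–CH2–C(I)=CH2) | C=C(I)C[C@@H]1O[C@@H]3[C@H]2[C@@H](CC[C@@](C)(O[Si](CC)(CC)CC)[C@H]21)[C@@H](C)C(=O)O[C@@]3(C)[C@H](OC(=O)CCCCCCC)CCO[Si](C)(C)C(C)(C)C | intermediate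
28 | 6,11-diol from 27 | C=C(I)C[C@@H]1O[C@@H]3[C@H]2[C@@H](CC[C@@](C)(O)[C@H]21)[C@@H](C)C(=O)O[C@@]3(C)[C@H](OC(=O)CCCCCCC)CCO | intermediate
29 | C6 aldehyde from 28 | C=C(I)C[C@@H]1O[C@@H]3[C@H]2[C@@H](CC[C@@](C)(O)[C@H]21)[C@@H](C)C(=O)O[C@@]3(C)[C@H](OC(=O)CCCCCCC)CC=O | intermediate
30 | alkenylchromium dichloride from 29 (not isolated) | C=C([Cr](Cl)Cl)C[C@@H]1O[C@@H]3[C@H]2[C@@H](CC[C@@](C)(O)[C@H]21)[C@@H](C)C(=O)O[C@@]3(C)[C@H](OC(=O)CCCCCCC)CC=O | intermediate
31 | 6-O-debutyryl target (6R alcohol, ten-membered ring closed) | C=C1C[C@@H]2O[C@@H]3[C@H]4[C@@H](CC[C@@](C)(O)[C@H]42)[C@@H](C)C(=O)O[C@@]3(C)[C@H](OC(=O)CCCCCCC)C[C@H]1O | intermediate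
32 | CNP0350718.2, (1S,2R,3S,4R,6R,9S,10R,11R,14R,15R) | C=C1C[C@@H]2O[C@@H]3[C@H]4[C@@H](CC[C@@](C)(O)[C@H]42)[C@@H](C)C(=O)O[C@@]3(C)[C@H](OC(=O)CCCCCCC)C[C@H]1OC(=O)CCC | target

**Totals and risks**

Total: 21 steps. Longest linear sequence: 20 steps (3 → 32, steps 2–21); step 1 is a one-step branch.

Steps most likely to fail:

1. Step 20. The ten-membered ring across the 2,5-trans tetrahydrofuran is strained, so protonation or dimerization of the alkenylchromium species may outrun cyclization, and selection of the aldehyde face may be poor. Fallback: keep the alkyne and close the ring by a nickel-catalysed reductive alkyne–aldehyde coupling in place of the organochromium addition. From 25, HF·pyridine should give the alkynyl diol F1 and Dess–Martin oxidation the ynal F2. Ni(cod)2 (zerovalent nickel), the bulky carbene 1,3-bis(2,6-diisopropylphenyl)imidazol-2-ylidene and Et3SiH at high dilution should join C6 to the internal alkyne carbon C7 through an oxanickelacycle and give the exocyclic-methylene silyl ether F3. HF·pyridine then brings the route back at 31.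

2. Step 15. The peracid may attack the wrong olefin face, and the acid-catalysed opening may lose stereospecificity through ionization at tertiary C3 or cleave a silyl ether. Fallback: replace the epoxide by a halonium ion whose face is chosen by the tethered carboxylate itself. From 22, iodolactonization (I2, NaHCO3, MeCN, 0 °C) should give the iodolactone F4, with the lactone oxygen on C3 and iodine anti on C4. Silver octanoate (AgO2C(CH2)6CH3, toluene, 60 °C) then replaces iodine with net retention through the lactone-bridged dioxolanylium ion (Prévost-type double inversion). This returns to the route at 25 and bypasses 24.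

3. Step 7. The hydride may reduce the ketone or lactone carbonyl in 1,2-fashion, the enolate may be protonated before ring closure, or a non-chelated aldol may give the C11 epimer. Fallback: separate the two events. From 11, [(Ph3P)CuH]6 with Me3SiCl at −78 °C should trap the conjugate-reduction product as the silyl ketene acetal F5, with C1 already set. Anhydrous fluoride (Bu4N+ Ph3SiF2−, THF, −78 → 0 °C) then triggers the intramolecular aldol addition to the ketone through an open transition state and returns to the route at 13.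

**Further compounds**

F1 | step 20 | alkynyl diol: 25 without both silyl groups (6-OH, 11-OH) | C#CC[C@@H]1O[C@@H]3[C@H]2[C@@H](CC[C@@](C)(O)[C@H]21)[C@@H](C)C(=O)O[C@@]3(C)[C@H](OC(=O)CCCCCCC)CCO
F2 | step 20 | ynal: C6 aldehyde of F1 | C#CC[C@@H]1O[C@@H]3[C@H]2[C@@H](CC[C@@](C)(O)[C@H]21)[C@@H](C)C(=O)O[C@@]3(C)[C@H](OC(=O)CCCCCCC)CC=O
F3 | step 20 | 6-O-triethylsilyl ether of 31 | C=C1C[C@@H]2O[C@@H]3[C@H]4[C@@H](CC[C@@](C)(O)[C@H]42)[C@@H](C)C(=O)O[C@@]3(C)[C@H](OC(=O)CCCCCCC)C[C@H]1O[Si](CC)(CC)CC
F4 | step 15 | iodolactone: 24 with iodine in place of the 4-hydroxyl | C#CC[C@@H]1O[C@@H]3[C@H]2[C@@H](CC[C@@](C)(O[Si](CC)(CC)CC)[C@H]21)[C@@H](C)C(=O)O[C@@]3(C)[C@H](I)CCO[Si](C)(C)C(C)(C)C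
F5 | step 7 | trimethylsilyl ketene acetal (2-trimethylsilyloxy-4,5-dihydrofuran) from 11, C1–H set | C[Si](C)(C)OC=2O[C@@H](/C(C)=C\CCO[Si](C)(C)C(C)(C)C)[C@H](C=2)[C@@H](CCC(C)=O)C(C)=C
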